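All runs were generated by integration for an exercise; the scatter is artificial.

The reckoning for zeta starts with an easy division: single product at the end of a run, over the equivalents of partner charged.

| setting | south-east | north-east | beta | theta | zeta |
|---|---|---|---|---|---|
| substrate | 0.010 M | 0.010 M | 0.010 M | 0.010 M | 0.010 M |
| partner | 0.29 equiv | 2.4 equiv | 4.00 equiv | 2.00 equiv | 0.500 equiv |
| remark | run made earlier | run made earlier |  |  |  |
| time |  |  | 10 min | 10 min | 10 min |

| run | time / min | single product / % |
|---|---|---|
| south-east | 0.500 | 7.0 |
| south-east | 1.50 | 11.3 |
| south-east | 3.00 | 11.2 |
| south-east | 4.00 | 12.1 |
| south-east | 6.00 | 12.5 |
| south-east | 8.00 | 12.6 |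
| south-east | 10.0 | 12.7 |
| north-east | 0.500 | 36.1 |
| north-east | 1.50 | 40.1 |
| north-east | 3.00 | 38.7 |
| north-east | 4.00 | 38.6 |
| north-east | 6.00 | 36.7 |
| north-east | 8.00 | 35.9 |
| north-east | 10.0 | 35.2 |

(standard deviation of a reading: 0.5 percentage points)

- reactions considered so far: substrate + partner -> single product; substrate + partner -> other mono adduct; partner + single product -> double product; partner + other mono adduct -> double product; partner <-> dormant form

- which of these holds the largest part of the substrate at the end of beta (double product / single product / other mono adduct / substrate)
- which of these holds the largest part of the substrate at the end of theta (double product / single product / other mono adduct / substrate)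
- which of these holds the largest part of the substrate at the end of zeta (double product / single product / other mono adduct / substrate)
- how much single product is there at the end of zeta, in percent of the substrate charged

Substrate takes up partner to give single product or other mono adduct, either of these can take a second partner to give double product, and partner also exchanges with a dormant form.

In the south-east flask, at 10.0 min, the division gives

return = 12.7% / 0.29 equiv = 0.438

This is the return, single product per equivalent of partner charged, and it is a reading with the scatter of its readings. The north-east flask returns 0.147, less. This reckoning assumes that, at this substrate concentration and time, each further equivalent returns less than the one before, so that single product bends downward against charge. The line from zero through south-east then lies above the curve at the zeta charge: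

upper bound = return × 0.500 equiv = 21.9%

The straight line between the two runs lies below it:

lower bound = 12.7% + 0.0995 × (35.2% − 12.7%) = 14.9%

The forecast gave 21.8% for zeta, within 20% to 23.2%, just under the upper bound, while its high end lies above it. It stands on the same reading, “about 0.44 of the partner ends up as single product”, so this closeness is no check. It named other mono adduct for beta, other mono adduct for theta and substrate for zeta.

The flasks give double product in beta (79.0%), single product in theta (38.9%) and substrate in zeta (65.5%). Single product in zeta is 20.9%, inside the bracket.

    substrate + partner → single product (k = 1.50 M⁻¹ s⁻¹)
    substrate + partner → other mono adduct (k = 0.830 M⁻¹ s⁻¹)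
    partner + single product → double product (k = 0.610 M⁻¹ s⁻¹)
    partner + other mono adduct → double product (k = 0.890 M⁻¹ s⁻¹)
    partner ⇌ dormant form (K = 13.0, k = 0.0110 s⁻¹)

At 0.390 min in zeta, the half-life of partner is 0.93 min by its reaction with substrate to give single product, and 1.1 min by the forward turning into dormant form taken alone. At 10.0 min in zeta, the rate at which partner goes to single product, over the forward rate alone at which it goes to dormant form, is 0.89, with partner, the limiting reagent, at 0.77% of its charge and dormant form at 0.00128 M. The return in zeta is 0.418. Below the south-east charge the same line should lie under the curve: at 0.120 equiv of partner, the neighbour of zeta, it gives 5.26%, and that flask holds 5.70% of single product at 10.0 min.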